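**Retrosynthetic overview**
1. Target 11 ⇐ ethyl ester 10 (saponification) ⇐ ethyl 1-methylpyrrole-2-carboxylate 9. All three C–Br bonds are made last, by exhaustive electrophilic bromination.
2. 9 ⇐ symmetric 2,5-diester 7, by mono-saponification (8) and protodecarboxylation.
3. 7 ⇐ 3,4-dihydroxypyrrole 5, by bis-triflation (6) and palladium/formate deoxygenation.
4. 5 ⇐ diethyl N-methyliminodiacetate 2 + diethyl oxalate 3. An intermolecular crossed Claisen condensation makes C2–C3 and a Dieckmann closure makes C4–C5, so this one operation forms the only ring, the pyrrole.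
5. 2 ⇐ N-methyliminodiacetic acid 1, which already carries N–CH3, C2, C5 and the carboxyl carbon.

Assumption: the target is a planar, achiral pyrrole with no stereocentre, so there is no enantiomer to select and no stereocontrol is needed.

**Route**

Step 1
Reactants: 1 N-methyliminodiacetic acid
Product: 2 diethyl N-methyliminodiacetate
Conditions: SOCl2 (2.5 equiv), EtOH, 0 °C → reflux, 6 h; then aq. NaHCO3
Reagents that add atoms: ethanol, CCO
Why: Fischer-type esterification driven by HCl made in situ while SOCl2 consumes the water, with the protonated tertiary amine inert and no stereocentre formed.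

Step 2
Reactants: 2 diethyl N-methyliminodiacetate; 3 diethyl oxalate
Product: 5 diethyl 3,4-dihydroxy-1-methyl-1H-pyrrole-2,5-dicarboxylate, via acyclic oxalyl Claisen adduct 4 (not isolated)
Conditions: NaOEt (2.5 equiv), EtOH, reflux, 16 h; then 2 M HCl, 0 °C, pH 3
Reagents that add atoms: none
Why: In this Hinsberg-type pyrrole synthesis the ester enolate of 2 attacks the non-enolisable, highly electrophilic oxalate in an intermolecular crossed Claisen condensation (C2–C3), the second glycinate arm closes the ring by Dieckmann condensation (C4–C5), and irreversible formation of the aromatic bis-enolate drives both equilibria and erases the transient stereocentre of 4.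

Step 3
Reactants: 5 diethyl 3,4-dihydroxy-1-methyl-1H-pyrrole-2,5-dicarboxylate
Product: 6 diethyl 1-methyl-3,4-bis{[(trifluoromethyl)sulfonyl]oxy}-1H-pyrrole-2,5-dicarboxylate
Conditions: Tf2O (2.4 equiv), pyridine (5 equiv), CH2Cl2, 0 °C → rt, 3 h
Reagents that add atoms: trifluoromethanesulfonic anhydride, O=S(=O)(OS(=O)(=O)C(F)(F)F)C(F)(F)F
Why: O-sulfonylation of the two acidic enolic hydroxyl groups is fast and clean because the ring carbons are all substituted and deactivated by two esters, and no stereocentre is formed.

Step 4
Reactants: 6 diethyl 1-methyl-3,4-bis{[(trifluoromethyl)sulfonyl]oxy}-1H-pyrrole-2,5-dicarboxylate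
Product: 7 diethyl 1-methyl-1H-pyrrole-2,5-dicarboxylate
Conditions: Pd(OAc)2 (5 mol %), 1,3-bis(diphenylphosphino)propane (6 mol %), HCO2H (5 equiv), Et3N (7.5 equiv), DMF, 70 °C, 4 h
Reagents that add atoms: none
Why: In this palladium-catalysed transfer hydrogenolysis of aryl triflates each electron-poor C–OTf bond adds oxidatively to zerovalent palladium, formate replaces triflate and loses CO2, and C–H reductive elimination follows, leaving the esters untouched and creating no stereocentre.

Step 5
Reactants: 7 diethyl 1-methyl-1H-pyrrole-2,5-dicarboxylate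
Product: 8 5-(ethoxycarbonyl)-1-methyl-1H-pyrrole-2-carboxylic acid
Conditions: KOH (1.05 equiv), EtOH/H2O 9:1, 50 °C, 12 h; then 1 M HCl
Reagents that add atoms: potassium hydroxide, [K+].[OH-]
Why: Mono-saponification of a symmetric diester stops after one ester because base is limiting and the electron-releasing carboxylate deactivates the remaining vinylogous carbamate ester, while acid/base extraction removes any 7, and no stereocentre is formed.

Step 6
Reactants: 8 5-(ethoxycarbonyl)-1-methyl-1H-pyrrole-2-carboxylic acid
Product: 9 ethyl 1-methyl-1H-pyrrole-2-carboxylate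
Conditions: Ag2CO3 (10 mol %), AcOH (5 mol %), DMSO, 120 °C, 16 h
Reagents that add atoms: none
Why: In this silver-catalysed protodecarboxylation of a heteroaromatic 2-carboxylic acid the silver carboxylate loses CO2 to a pyrrol-2-yl silver species stabilised by the adjacent nitrogen and the remote ester, protonation then gives the C–H bond, and no stereocentre is formed.

Step 7
Reactants: 9 ethyl 1-methyl-1H-pyrrole-2-carboxylate
Product: 10 ethyl 3,4,5-tribromo-1-methyl-1H-pyrrole-2-carboxylate
Conditions: Br2 (3.6 equiv), AcOH, dark, rt → 60 °C, 6 h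
Reagents that add atoms: bromine, BrBr
Why: Threefold electrophilic aromatic substitution fills C4 and C5 quickly and C3 on warming because the pyrrole stays nucleophilic enough despite the ester, the ester blocks ipso bromodecarboxylation at C2, ionic conditions in the dark spare the N-methyl group, and no stereocentre is formed.

Step 8
Reactants: 10 ethyl 3,4,5-tribromo-1-methyl-1H-pyrrole-2-carboxylate
Product: 11 3,4,5-tribromo-1-methyl-1H-pyrrole-2-carboxylic acid
Conditions: LiOH (3 equiv), THF/EtOH/H2O 2:1:1, 50 °C, 12 h; then 1 M HCl, 0 °C, pH 2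
Reagents that add atoms: lithium hydroxide, [Li+].[OH-]
Why: Saponification by acyl–oxygen cleavage is helped by the three electron-withdrawing bromines, the pyrrole C–Br bonds do not undergo nucleophilic substitution, cold acidification avoids decarboxylation, and no stereocentre is present.

**Compound list**
1 | N-methyliminodiacetic acid | CN(CC(=O)O)CC(=O)O | starting material
2 | diethyl N-methyliminodiacetate | CCOC(=O)CN(C)CC(=O)OCC | intermediate
3 | diethyl oxalate | CCOC(=O)C(=O)OCC | starting material
4 | acyclic oxalyl Claisen adduct, diethyl 2-[(2-ethoxy-2-oxoethyl)(methyl)amino]-3-oxobutanedioate (racemic, enolisable, present as its sodium enolate, not isolated) | CCOC(=O)CN(C)C(C(=O)OCC)C(=O)C(=O)OCC | intermediate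
5 | diethyl 3,4-dihydroxy-1-methyl-1H-pyrrole-2,5-dicarboxylate | CCOC(=O)c1c(O)c(O)c(C(=O)OCC)n1C | intermediate
6 | diethyl 1-methyl-3,4-bis{[(trifluoromethyl)sulfonyl]oxy}-1H-pyrrole-2,5-dicarboxylate | CCOC(=O)c1c(OS(=O)(=O)C(F)(F)F)c(OS(=O)(=O)C(F)(F)F)c(C(=O)OCC)n1C | intermediate
7 | diethyl 1-methyl-1H-pyrrole-2,5-dicarboxylate | CCOC(=O)c1ccc(C(=O)OCC)n1C | intermediate
8 | 5-(ethoxycarbonyl)-1-methyl-1H-pyrrole-2-carboxylic acid | CCOC(=O)c1ccc(C(=O)O)n1C | intermediate
9 | ethyl 1-methyl-1H-pyrrole-2-carboxylate | CCOC(=O)c1cccn1C | intermediate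
10 | ethyl 3,4,5-tribromo-1-methyl-1H-pyrrole-2-carboxylate | CCOC(=O)c1c(Br)c(Br)c(Br)n1C | intermediate
11 | 3,4,5-tribromo-1-methyl-1H-pyrrole-2-carboxylic acid | Cn1c(Br)c(Br)c(Br)c1C(=O)O | target

**Total step count:** 8. **Longest linear sequence:** 8.

**Three steps most likely to fail**

Step 4, double reductive detriflation. The risks are S–O cleavage back to the hydroxypyrrole and stalling at the monotriflate. The fallback sets out from 5 and comes back at 7. It replaces sulfonate activation and homogeneous palladium/formate chemistry with heteroaryl ether activation. Both hydroxyl groups are O-arylated with 5-chloro-1-phenyl-1H-tetrazole (K2CO3, DMF, 70 °C) to give diethyl 1-methyl-3,4-bis[(1-phenyl-1H-tetrazol-5-yl)oxy]-1H-pyrrole-2,5-dicarboxylate F1. The two pyrrole C–O bonds are then cleaved by heterogeneous hydrogenolysis (H2, 3 bar, Pd/C, EtOH, 40 °C). This leaves the ester-deactivated pyrrole intact and delivers 7.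

Step 6, protodecarboxylation. The risks are sluggish CO2 loss and loss of the fairly volatile 9 on isolation. The fallback sets out from 8 and comes back at 10, so 9 is never made. The carboxyl group is used as the placeholder for the C5 bromine instead of being replaced by hydrogen. Br2 (2.2 equiv) in AcOH at room temperature gives 3,4-dibromo-5-(ethoxycarbonyl)-1-methyl-1H-pyrrole-2-carboxylic acid F2. Its carboxylate (NaHCO3, aq. MeCN) is then treated with Br2 (1.1 equiv), and ipso attack at the fully substituted α-carbon with loss of CO2 (bromodecarboxylation) gives 10. If ipso attack occurs before the β-brominations, it leads to the same product.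

Step 5, mono-saponification. The risk is a mixture of diester, half ester and diacid. The fallback sets out from 7 and comes back at 9, and it moves the desymmetrisation from the hydrolysis to the decarboxylation. Excess KOH (aq. EtOH, reflux, then HCl) gives 1-methyl-1H-pyrrole-2,5-dicarboxylic acid F3. Ag2CO3 (10 mol %) and AcOH (5 mol %) in DMSO at 110 °C, followed by HPLC, remove one carboxyl group. This first loss is the faster one because the second carboxyl group acts as an acceptor, and it gives 1-methyl-1H-pyrrole-2-carboxylic acid F4. Fischer esterification (EtOH, cat. H2SO4, reflux) then gives 9.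

**Further compounds**
F1 | step 4 | diethyl 1-methyl-3,4-bis[(1-phenyl-1H-tetrazol-5-yl)oxy]-1H-pyrrole-2,5-dicarboxylate | CCOC(=O)c1c(Oc2nnnn2-c2ccccc2)c(Oc2nnnn2-c2ccccc2)c(C(=O)OCC)n1C
F2 | step 6 | 3,4-dibromo-5-(ethoxycarbonyl)-1-methyl-1H-pyrrole-2-carboxylic acid | CCOC(=O)c1c(Br)c(Br)c(C(=O)O)n1C
F3 | step 5 | 1-methyl-1H-pyrrole-2,5-dicarboxylic acid | Cn1c(C(=O)O)ccc1C(=O)O
F4 | step 5 | 1-methyl-1H-pyrrole-2-carboxylic acid | Cn1cccc1C(=O)O
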